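## Retrosynthetic overview

1. The target comes from its 7‑O‑prenyl ether by an aromatic Claisen rearrangement, so the prenyl ether serves as the 7‑OH protecting group until the last step.
2. That ether comes from a 2‑hydroxychalcone carrying a masked catechol and an (S)‑epoxide, by one reductive double cyclisation: the chromanol ring (D) closes first by 6‑endo phenol–epoxide opening, then the flavan ring (C) closes via a flavylium ion and two hydride transfers, the second setting C2.
3. The chalcone comes from a Claisen–Schmidt condensation of the B‑ring methyl ketone with 2‑hydroxy‑4‑prenyloxybenzaldehyde.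
4. The B‑ring ketone comes from 3′,4′‑dimethoxyacetophenone by bromination, demethylation, O4‑reverse‑prenylation and Claisen (C3′ prenyl), Shi epoxidation, then Stille prenylation at C2′ after the first prenyl is already epoxidised.

Assumptions: the (R)‑acid in step 9 is taken to give (2S) (if a model substrate shows the opposite sense, the (S)‑acid is used); the 1‑ethoxyethyl (EE) acetal carbons are epimer mixtures and are left unassigned in the SMILES.

## Route

Step 1
Reactants: 1 1-(3,4-dimethoxyphenyl)ethan-1-one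
Product: 2 1-(2-bromo-4,5-dimethoxyphenyl)ethan-1-one
Conditions: NBS (1.05 equiv), MeCN, rt
Reagents that add atoms: N-bromosuccinimide, O=C1CCC(=O)N1Br
Why: Electrophilic aromatic bromination goes para to the 3‑OMe group (the donor not conjugated to the acetyl), the position at which veratraldehyde brominates, and NBS in MeCN without acid leaves the methyl ketone alone.

Step 2
Reactants: 2 1-(2-bromo-4,5-dimethoxyphenyl)ethan-1-one
Product: 3 1-(2-bromo-4,5-dihydroxyphenyl)ethan-1-one
Conditions: BBr3 (2.5 equiv), CH2Cl2, −78 °C to rt; H2O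
Reagents that add atoms: none
Why: BBr3 demethylation (Lewis‑acid ether cleavage) frees the catechol; the aryl bromide and ketone are inert.

Step 3
Reactants: 3 1-(2-bromo-4,5-dihydroxyphenyl)ethan-1-one
Product: 4 1-[2-bromo-5-hydroxy-4-(2-methylbut-3-en-2-yloxy)phenyl]ethan-1-one
Conditions: Pd(PPh3)4 (2 mol%), methyl 2-methylbut-3-en-2-yl carbonate (1.1 equiv), THF, 0 °C
Reagents that add atoms: methyl 2-methylbut-3-en-2-yl carbonate, COC(=O)OC(C)(C)C=C
Why: Tsuji–Trost O‑allylation, in which the more acidic phenoxide (4‑OH, para to the acetyl) attacks the tertiary terminus of the π‑prenyl‑Pd complex to give the reverse‑prenyl ether, at a temperature where the aryl bromide does not add to Pd(0).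

Step 4
Reactants: 4 1-[2-bromo-5-hydroxy-4-(2-methylbut-3-en-2-yloxy)phenyl]ethan-1-one
Product: 6 1-[2-bromo-4,5-bis(1-ethoxyethoxy)-3-(3-methylbut-2-en-1-yl)phenyl]ethan-1-one, via catechol 5 (not isolated)
Conditions: PhMe, 110 °C; then rt, ethyl vinyl ether (6 equiv), PPTS (5 mol%)
Reagents that add atoms: ethyl vinyl ether, C=COCC
Why: The aromatic Claisen rearrangement ([3,3]) can deliver the allyl unit only to C3, the one free ortho position, with allylic inversion to the normal prenyl group, and the air‑sensitive catechol is capped in the same pot as its bis‑EE acetal (acid‑catalysed addition to the vinyl ether).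

Step 5
Reactants: 6 1-[2-bromo-4,5-bis(1-ethoxyethoxy)-3-(3-methylbut-2-en-1-yl)phenyl]ethan-1-one
Product: 7 1-[2-bromo-3-{[(2S)-3,3-dimethyloxiran-2-yl]methyl}-4,5-bis(1-ethoxyethoxy)phenyl]ethan-1-one
Conditions: ent‑Shi ketone (L‑fructose‑derived, 30 mol%), Oxone, K2CO3, Bu4NHSO4 (cat.), MeCN–DMM/aq. borate–EDTA buffer (pH 10.5), 0 °C
Reagents that add atoms: Oxone (potassium peroxymonosulfate), [K+].[O-]S(=O)(=O)OO
Why: Shi asymmetric epoxidation of the only electron‑rich alkene, where the dioxirane of the L‑fructose‑derived ketone attacks through the spiro transition state to give the (S)‑epoxide (the D‑fructose ketone gives R); base‑stable EE groups, aryl bromide and aryl ketone survive.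

Step 6
Reactants: 7 1-[2-bromo-3-{[(2S)-3,3-dimethyloxiran-2-yl]methyl}-4,5-bis(1-ethoxyethoxy)phenyl]ethan-1-one
Product: 8 1-[3-{[(2S)-3,3-dimethyloxiran-2-yl]methyl}-4,5-bis(1-ethoxyethoxy)-2-(3-methylbut-2-en-1-yl)phenyl]ethan-1-one
Conditions: tributyl(prenyl)stannane (1.5 equiv), Pd(Pt‑Bu3)2 (5 mol%), CsF (2 equiv), dioxane, 90 °C
Reagents that add atoms: tributyl(3-methylbut-2-en-1-yl)stannane, CCCC[Sn](CCCC)(CCCC)CC=C(C)C
Why: Stille coupling at the C–Br bond ortho to the acetyl group (activated for oxidative addition) with a bulky phosphine and fluoride activation transfers the prenyl group mainly through its α‑carbon; because the first prenyl is already an epoxide, the two prenyl units stay differentiated.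

Step 7
Reactants: 9 2,4-dihydroxybenzaldehyde
Product: 10 2-hydroxy-4-(3-methylbut-2-en-1-yloxy)benzaldehyde
Conditions: prenyl bromide (1.05 equiv), K2CO3 (1.0 equiv), acetone, rt
Reagents that add atoms: 1-bromo-3-methylbut-2-ene, CC(C)=CCBr
Why: Williamson etherification is selective for the 4‑OH, which is the more acidic phenol and is not hydrogen‑bonded to the aldehyde.

Step 8
Reactants: 8 1-[3-{[(2S)-3,3-dimethyloxiran-2-yl]methyl}-4,5-bis(1-ethoxyethoxy)-2-(3-methylbut-2-en-1-yl)phenyl]ethan-1-one; 10 2-hydroxy-4-(3-methylbut-2-en-1-yloxy)benzaldehyde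
Product: 11 (E)-1-[3-{[(2S)-3,3-dimethyloxiran-2-yl]methyl}-4,5-bis(1-ethoxyethoxy)-2-(3-methylbut-2-en-1-yl)phenyl]-3-[2-hydroxy-4-(3-methylbut-2-en-1-yloxy)phenyl]prop-2-en-1-one
Conditions: KOH (50% aq.), EtOH, rt, 48 h; NH4Cl work‑up
Reagents that add atoms: none
Why: Claisen–Schmidt aldol condensation gives the thermodynamic E‑enone; the trisubstituted epoxide and the acetals are stable to hydroxide at rt.

Step 9
Reactants: 11 (E)-1-[3-{[(2S)-3,3-dimethyloxiran-2-yl]methyl}-4,5-bis(1-ethoxyethoxy)-2-(3-methylbut-2-en-1-yl)phenyl]-3-[2-hydroxy-4-(3-methylbut-2-en-1-yloxy)phenyl]prop-2-en-1-one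
Product: 15 (3S)-2,2-dimethyl-5-(3-methylbut-2-en-1-yl)-6-[(2S)-7-(3-methylbut-2-en-1-yloxy)chroman-2-yl]chroman-3,8-diol, via chromanol chalcone 12 (not isolated), via flavylium ion 13 (not isolated), via 4H-chromene 14 (not isolated)
Conditions: (R)‑3,3′‑bis(2,4,6‑triisopropylphenyl)‑BINOL N‑triflylphosphoramide (10 mol%), Hantzsch ester (2.5 equiv), MeOH (5 equiv), CHCl3, 0 to 40 °C, dark
Reagents that add atoms: none
Why: Proposed new method: the chiral acid transfers both EE groups to MeOH and activates the epoxide so that the freed 4‑OH closes the chromanol ring by 6‑endo attack at the tertiary carbon (the (S)‑carbinol carbon is not touched), then dehydrates the 2‑hydroxychalcone to a flavylium ion (second ring) that takes hydride at C4 from the Hantzsch ester, and the resulting 4H‑chromene is protonated at C3 to a 2‑aryl oxocarbenium/chiral‑anion pair whose face‑selective second hydride transfer sets C2 as (S); the closest known chemistry is the chiral‑phosphoric‑acid/Hantzsch‑ester cascade transfer hydrogenation of 2‑arylquinolines (1,4‑ then 1,2‑hydride addition) and Brønsted‑acid transfer hydrogenation of benzopyrylium ions, combined with acid‑catalysed 6‑endo phenol–epoxide cyclisation.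

Step 10
Reactants: 15 (3S)-2,2-dimethyl-5-(3-methylbut-2-en-1-yl)-6-[(2S)-7-(3-methylbut-2-en-1-yloxy)chroman-2-yl]chroman-3,8-diol
Product: 16 (3S)-6-[(2S)-7-hydroxy-6-(2-methylbut-3-en-2-yl)chroman-2-yl]-2,2-dimethyl-5-(3-methylbut-2-en-1-yl)chroman-3,8-diol
Conditions: Eu(fod)3 (10 mol%), CHCl3, 60 °C
Reagents that add atoms: none
Why: The Eu(fod)3‑catalysed aromatic Claisen rearrangement ([3,3]) moves the prenyl group from O7 to C6 with allylic inversion (giving the 1,1‑dimethylallyl group) and releases the 7‑OH; C6 (para to O1) is preferred over C8, which lies between two oxygens and is crowded for the tertiary terminus, C4a is blocked so no para migration follows, and no stereocentre is touched.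

## Compound list

1 | 1-(3,4-dimethoxyphenyl)ethan-1-one (3′,4′-dimethoxyacetophenone) | CC(=O)c1ccc(OC)c(OC)c1 | starting material
2 | 1-(2-bromo-4,5-dimethoxyphenyl)ethan-1-one | CC(=O)c1cc(OC)c(OC)cc1Br | intermediate
3 | 1-(2-bromo-4,5-dihydroxyphenyl)ethan-1-one | CC(=O)c1cc(O)c(O)cc1Br | intermediate
4 | 1-[2-bromo-5-hydroxy-4-(2-methylbut-3-en-2-yloxy)phenyl]ethan-1-one | CC(=O)c1cc(O)c(OC(C)(C)C=C)cc1Br | intermediate
5 | 1-[2-bromo-4,5-dihydroxy-3-(3-methylbut-2-en-1-yl)phenyl]ethan-1-one | CC(=O)c1cc(O)c(O)c(CC=C(C)C)c1Br | intermediate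
6 | 1-[2-bromo-4,5-bis(1-ethoxyethoxy)-3-(3-methylbut-2-en-1-yl)phenyl]ethan-1-one (acetal carbons unassigned) | CC(=O)c1cc(OC(C)OCC)c(OC(C)OCC)c(CC=C(C)C)c1Br | intermediate
7 | 1-[2-bromo-3-{[(2S)-3,3-dimethyloxiran-2-yl]methyl}-4,5-bis(1-ethoxyethoxy)phenyl]ethan-1-one (acetal carbons unassigned) | CC(=O)c1cc(OC(C)OCC)c(OC(C)OCC)c(C[C@@H]2OC2(C)C)c1Br | intermediate
8 | 1-[3-{[(2S)-3,3-dimethyloxiran-2-yl]methyl}-4,5-bis(1-ethoxyethoxy)-2-(3-methylbut-2-en-1-yl)phenyl]ethan-1-one (acetal carbons unassigned) | CC(=O)c1cc(OC(C)OCC)c(OC(C)OCC)c(C[C@@H]2OC2(C)C)c1CC=C(C)C | intermediate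
9 | 2,4-dihydroxybenzaldehyde | O=Cc1ccc(O)cc1O | starting material
10 | 2-hydroxy-4-(3-methylbut-2-en-1-yloxy)benzaldehyde | O=Cc1ccc(OCC=C(C)C)cc1O | intermediate
11 | (E)-1-[3-{[(2S)-3,3-dimethyloxiran-2-yl]methyl}-4,5-bis(1-ethoxyethoxy)-2-(3-methylbut-2-en-1-yl)phenyl]-3-[2-hydroxy-4-(3-methylbut-2-en-1-yloxy)phenyl]prop-2-en-1-one (acetal carbons unassigned) | CC(C)=CCOc1ccc(/C=C/C(=O)c2cc(OC(C)OCC)c(OC(C)OCC)c(C[C@@H]3OC3(C)C)c2CC=C(C)C)c(O)c1 | intermediate
12 | (E)-1-[(3S)-3,8-dihydroxy-2,2-dimethyl-5-(3-methylbut-2-en-1-yl)chroman-6-yl]-3-[2-hydroxy-4-(3-methylbut-2-en-1-yloxy)phenyl]prop-2-en-1-one | CC(C)=CCOc1ccc(/C=C/C(=O)c2cc(O)c3c(c2CC=C(C)C)C[C@H](O)C(C)(C)O3)c(O)c1 | intermediate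
13 | 2-[(3S)-3,8-dihydroxy-2,2-dimethyl-5-(3-methylbut-2-en-1-yl)chroman-6-yl]-7-(3-methylbut-2-en-1-yloxy)chromenylium cation (flavylium; counter-ion is the chiral phosphoramidate) | CC(C)=CCOc1ccc2ccc(-c3cc(O)c4c(c3CC=C(C)C)C[C@H](O)C(C)(C)O4)[o+]c2c1 | intermediate
14 | (3S)-2,2-dimethyl-5-(3-methylbut-2-en-1-yl)-6-[7-(3-methylbut-2-en-1-yloxy)-4H-chromen-2-yl]chroman-3,8-diol | CC(C)=CCOc1ccc2c(c1)OC(c1cc(O)c3c(c1CC=C(C)C)C[C@H](O)C(C)(C)O3)=CC2 | intermediate
15 | (3S)-2,2-dimethyl-5-(3-methylbut-2-en-1-yl)-6-[(2S)-7-(3-methylbut-2-en-1-yloxy)chroman-2-yl]chroman-3,8-diol | CC(C)=CCOc1ccc2c(c1)O[C@H](c1cc(O)c3c(c1CC=C(C)C)C[C@H](O)C(C)(C)O3)CC2 | intermediate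
16 | (3S)-6-[(2S)-7-hydroxy-6-(2-methylbut-3-en-2-yl)chroman-2-yl]-2,2-dimethyl-5-(3-methylbut-2-en-1-yl)chroman-3,8-diol (CNP0323011.1) | C=CC(C)(C)c1cc2c(cc1O)O[C@H](c1cc(O)c3c(c1CC=C(C)C)C[C@H](O)C(C)(C)O3)CC2 | target

## Step count and risks

Total step count: 10. Longest linear sequence: 9 steps (steps 1–6, 8, 9, 10).

The three steps most likely to fail:

Step 9. The enantioselectivity of the second hydride transfer is unproven, and the aryl prenyl ether must survive the acid. The fallback sets out from 11 and sets C2 by catalyst‑controlled ketone reduction and SN2 closure instead. Asymmetric transfer hydrogenation with RuCl[(R,R)‑TsDPEN](p‑cymene) and HCO2Na in water–MeOH reduces the C=C and then the C=O bond to the (R)‑1,3‑diarylpropan‑1‑ol F1. Mitsunobu cyclisation (PPh3, DIAD, THF, 0 °C) closes the flavan ring with inversion to the (2S)‑flavan epoxide bis‑EE ether F2. PPTS in MeOH then removes the EE groups and closes the chromanol ring 6‑endo, and the route is rejoined at 15.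

Step 10. The rearrangement may give C8 as well as C6, or the Lewis acid may cleave the prenyl ether. The fallback sets out from 8 and replaces the sigmatropic step by a cross‑coupling. 5‑Bromo‑2,4‑dihydroxybenzaldehyde F3 is protected at the 4‑OH with ethyl vinyl ether/PPTS to give 5‑bromo‑4‑(1‑ethoxyethoxy)‑2‑hydroxybenzaldehyde F4. This is condensed with 8 under the step 8 conditions to the bromo chalcone F5, which is taken through the step 9 conditions to the 6‑bromo‑7‑hydroxyflavan F6. A ligand‑controlled, γ‑selective Pd‑catalysed Suzuki–Miyaura coupling with prenylboronic acid pinacol ester (K3PO4, THF–H2O) then installs the 1,1‑dimethylallyl group, and the route is rejoined at 16.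

Step 6. The bromide is flanked on both sides, and the prenyl group may transfer partly through its γ‑carbon. The fallback sets out from 7 and builds the prenyl group in two stages. A Stille coupling with allyltributylstannane (same catalyst, CsF), which has no α/γ issue and a smaller nucleophile, gives the 2‑allyl ketone F7. Cross‑metathesis with 2‑methyl‑2‑butene (Grubbs II, CH2Cl2, 40 °C) converts the allyl into the prenyl group, and the route is rejoined at 8.

## Further compounds

F1 | step 9 | (1R)-1-[3-{[(2S)-3,3-dimethyloxiran-2-yl]methyl}-4,5-bis(1-ethoxyethoxy)-2-(3-methylbut-2-en-1-yl)phenyl]-3-[2-hydroxy-4-(3-methylbut-2-en-1-yloxy)phenyl]propan-1-ol (acetal carbons unassigned) | O[C@@H](c1cc(OC(C)OCC)c(OC(C)OCC)c(C[C@@H]2OC2(C)C)c1CC=C(C)C)CCc1ccc(OCC=C(C)C)cc1O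
F2 | step 9 | (2S)-2-[3-{[(2S)-3,3-dimethyloxiran-2-yl]methyl}-4,5-bis(1-ethoxyethoxy)-2-(3-methylbut-2-en-1-yl)phenyl]-7-(3-methylbut-2-en-1-yloxy)chromane (acetal carbons unassigned) | CC(C)=CCOc1ccc2c(c1)O[C@H](c1cc(OC(C)OCC)c(OC(C)OCC)c(C[C@@H]3OC3(C)C)c1CC=C(C)C)CC2
F3 | step 10 | 5-bromo-2,4-dihydroxybenzaldehyde | O=Cc1cc(Br)c(O)cc1O
F4 | step 10 | 5-bromo-4-(1-ethoxyethoxy)-2-hydroxybenzaldehyde (acetal carbon unassigned) | O=Cc1cc(Br)c(OC(C)OCC)cc1O
F5 | step 10 | (E)-3-[5-bromo-4-(1-ethoxyethoxy)-2-hydroxyphenyl]-1-[3-{[(2S)-3,3-dimethyloxiran-2-yl]methyl}-4,5-bis(1-ethoxyethoxy)-2-(3-methylbut-2-en-1-yl)phenyl]prop-2-en-1-one (acetal carbons unassigned) | CCOC(C)Oc1cc(O)c(/C=C/C(=O)c2cc(OC(C)OCC)c(OC(C)OCC)c(C[C@@H]3OC3(C)C)c2CC=C(C)C)cc1Br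
F6 | step 10 | (3S)-6-[(2S)-6-bromo-7-hydroxychroman-2-yl]-2,2-dimethyl-5-(3-methylbut-2-en-1-yl)chroman-3,8-diol | Brc1cc2c(cc1O)O[C@H](c1cc(O)c3c(c1CC=C(C)C)C[C@H](O)C(C)(C)O3)CC2
F7 | step 6 | 1-[3-{[(2S)-3,3-dimethyloxiran-2-yl]methyl}-4,5-bis(1-ethoxyethoxy)-2-(prop-2-en-1-yl)phenyl]ethan-1-one (acetal carbons unassigned) | CC(=O)c1cc(OC(C)OCC)c(OC(C)OCC)c(C[C@@H]2OC2(C)C)c1CC=C
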